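1. A pitfall lies in maple's right-handed readings: the last, 0.3%, sits inside a scatter of 1 percentage point, so maple gives no usable excess.

in all of them: gas 150 mM (held); racemization catalyst 200 mM; impurity 1.9 mM
- maple: left-handed substrate 1 M; right-handed substrate 1 M; free catalyst 10 mM; the very flask that is asked about, followed so far
- cedar: left-handed substrate 1 M; right-handed substrate 1 M; free catalyst 20 mM; run made earlier
- flask: left-handed substrate 1.0 M; right-handed substrate 1.0 M; free catalyst 10 mM; time 4.0 d

| run | time / h | left-handed product / % | right-handed product / % |
|---|---|---|---|
| maple | 4.00 | 6.7 | 0.6 |
| maple | 8.00 | 13.1 | 0.4 |
| maple | 12.0 | 16.6 | 0 |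
| maple | 15.0 | 21.8 | 0 |
| maple | 20.0 | 30.3 | 0.3 |
| cedar | 3.00 | 4.5 | 0 |
| cedar | 6.00 | 12.2 | 0 |
| cedar | 10.0 | 18.7 | 1.7 |
| cedar | 20.0 | 33.0 | 0.7 |
| cedar | 40.0 | 64.8 | 3.0 |

(each reading ± 1 percentage point)

1. left-handed product and right-handed product together, in percent of the left-handed substrate and right-handed substrate charged together, at 4.0 d
2. excess of left-handed product over right-handed product in the product at 4.0 d
3. whether the exchange between left-handed substrate and right-handed substrate keeps pace with the reaction: how far the product's excess at 4.0 d gets from its value without exchange to its value with instant exchange (above 80% keeps pace, below 20% hardly takes part, else lags behind)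

- free catalyst is single-handed; left-handed substrate and right-handed substrate are mirror images of each other, charged as a racemate, each of them at the stated concentration
- the earlier runs were read with a standard deviation of 1 percentage point
- at the start none of the gas is in solution
- an excess is the difference of the two amounts in percent of their sum
- an excess is below zero if the other one leads

2. First, how much the given numbers matter. In these runs c(free catalyst) shows little effect on the pace: cedar has twice maple's charge, yet at 20.0 h it holds 33.0% of left-handed product against maple's 30.3%.

3. The slope of maple matters little too. Held straight, it would convert the whole charge in 66.0 h, which is less than the 96 h allowed, so y should come near completion.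

4. The number that must be known well is the one from which eP is reckoned. Cedar's left-handed product, 64.8%, has passed the 50.0% of the charge that started left-handed, so exchange is running.

5. The leak ratio, right-handed product over left-handed product, is read from cedar's last line as 0.0463. With the substrates near racemic, its inverse is the selectivity factor. One scatter on a reading of 3.0% is its main uncertainty.

6. An excess follows from the ratio as (1 − ratio)/(1 + ratio). If the ratio holds to the end, this reckoning gives eP 91.2%, and its answer is that exchange keeps pace.

7. The forecast says y 98%, eP 73% and lags behind, on the ground that “In the last stretch, right-handed substrate reacts directly”. Its eP is lower than this reckoning's.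

8. The flask gives y 97.6%, eP 92.4% and keeps pace, at 97% of the way.

    reagent + free catalyst + left-handed substrate → free catalyst + left-handed product (k = 2.60 M⁻² min⁻¹)
    reagent + free catalyst + right-handed substrate → free catalyst + right-handed product (k = 0.0880 M⁻² min⁻¹)
    left-handed substrate + racemization catalyst ⇌ right-handed substrate + racemization catalyst, rate k3*[racemization catalyst]*[left-handed substrate] forward; the back reaction follows from the equilibrium constant (k = 0.0160 M⁻¹ min⁻¹)
    gas ⇌ reagent, rate k4*(csat - [reagent]) (kL = 0.00440 min⁻¹)
    free catalyst + impurity → spent catalyst (k = 260 M⁻¹ min⁻¹)

9. The forecast's eP stands 19 points below the flask's. At 4.00 d the flask holds 3.72% of right-handed product beside 93.9% of left-handed product, where the leak ratio 0.0463 gives 4.35%. In the neighbour with 0.080 M of racemization catalyst, the same ratio on 91.5% of left-handed product gives 4.24%, and that neighbour holds 4.51% of right-handed product, at eP 90.6%.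

The numbers in the tables come from a simulation for an exercise; scatter was added.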